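**Retrosynthetic overview**

1. Target 15 is the all-cis (2R,3R,4R) tetrahydrofuran; it comes from silyl ether 14 by desilylation, and 14 from 1,4-diol 12 by closing the C5–O bond at the primary carbon (no stereocentre touched).
2. Diol 12 comes from all-cis lactone 11, which comes from benzylidene lactone 10 by hydrogenation from the open face (sets target C4); 10 is the aldol condensation product of lactone 6 and 2,4,5-trimethoxybenzaldehyde 7.
3. Key disconnection: the C2–C3 bond of the target (C5–C4 of lactone 6) is made by adding the β-carbon of enal 3, turned into a nucleophile (homoenolate) by a chiral carbene, to 3,4,5-trimethoxybenzaldehyde 4; this sets both stereocentres and closes the lactone.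
4. Enal 3 comes from cross-metathesis of allyl silyl ether 1 with crotonaldehyde 2.
5. Ring order: γ-lactone first (step 2), opened in step 5, tetrahydrofuran closed in step 6.

The chiral carbene of step 2 comes from a triazolium precatalyst, used as whichever enantiomer directs attack onto the Re face of 4 and gives (4R,5R)-6. The sense of induction is to be established on the first run; either antipode is made from the corresponding cis-1-amino-2-indanol.

**Route**

Step 1
Reactants: 1 tert-butyldimethyl(prop-2-en-1-yloxy)silane; 2 (E)-but-2-enal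
Product: 3 (E)-4-[(tert-butyldimethylsilyl)oxy]but-2-enal
Conditions: second-generation Hoveyda–Grubbs catalyst RuCl2(H2IMes)(=CH-C6H4-2-O-i-Pr) (2.5 mol %), 2 (4 equiv), CH2Cl2, 40 °C
Reagents that add atoms: none
Why: Olefin cross-metathesis of a reactive terminal allyl ether with an electron-poor enal favours the cross product and gives the E-enal under thermodynamic control, with propene leaving as gas.

Step 2
Reactants: 3 (E)-4-[(tert-butyldimethylsilyl)oxy]but-2-enal; 4 3,4,5-trimethoxybenzaldehyde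
Product: 6 (4R,5R)-4-{[(tert-butyldimethylsilyl)oxy]methyl}-5-(3,4,5-trimethoxyphenyl)oxolan-2-one, via carbene-bound homoenolate 5 (not isolated)
Conditions: cis-2-mesityl-5a,10b-dihydro-4H,6H-indeno[2,1-b][1,2,4]triazolo[4,3-d][1,4]oxazin-2-ium chloride (10 mol %, using the enantiomer that gives (4R,5R)-6), DBU (10 mol %), 4 (2 equiv), 3 added over 6 h, THF, 25 °C
Reagents that add atoms: none
Why: Proposed new method: the triazolylidene adds to the formyl carbon of 3 and a proton shift gives dienaminol 5, whose β-carbon is nucleophilic (homoenolate, d3 reactivity); this carbon attacks the Re face of 4 inside the indane-walled pocket through a hydrogen-bonded closed transition state that places aryl and CH2OSi cis, and the new alkoxide then acylates on the azolium carbonyl to close the lactone and release the carbene, so both stereocentres (lactone C4 and C5, later C3 and C2 of the target) are set in one event; the closest known reaction type is the NHC-catalysed homoenolate [3+2] annulation of enals with aryl aldehydes to cis-γ-butyrolactones, known with achiral imidazolylidenes and, enantioselectively, with this triazolium family for more activated carbonyl acceptors.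

Step 3
Reactants: 6 (4R,5R)-4-{[(tert-butyldimethylsilyl)oxy]methyl}-5-(3,4,5-trimethoxyphenyl)oxolan-2-one; 7 2,4,5-trimethoxybenzaldehyde
Product: 10 (3E,4R,5R)-4-{[(tert-butyldimethylsilyl)oxy]methyl}-3-[(2,4,5-trimethoxyphenyl)methylidene]-5-(3,4,5-trimethoxyphenyl)oxolan-2-one, via aldol adduct 8 (not isolated), via mesylate 9 (not isolated)
Conditions: LiN(SiMe3)2 (1.1 equiv), THF, −78 °C; 7 (1.2 equiv); MsCl (1.5 equiv), −78 → 0 °C; DBU (2.5 equiv), 0 → 25 °C, short contact
Reagents that add atoms: none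
Why: Aldol condensation: only the C3 methylene of the lactone is acidic, so its lithium enolate adds to 7 without touching C4 or C5, the aldolate is trapped as the mesylate and E1cB elimination gives the conjugated E-benzylidene lactone, erasing the two transient centres.

Step 4
Reactants: 10 (3E,4R,5R)-benzylidene lactone
Product: 11 (3R,4R,5R)-4-{[(tert-butyldimethylsilyl)oxy]methyl}-3-[(2,4,5-trimethoxyphenyl)methyl]-5-(3,4,5-trimethoxyphenyl)oxolan-2-one
Conditions: H2 (1 atm), 10% Pd/C, EtOAc, 25 °C, stopped after 1 equiv H2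
Reagents that add atoms: none
Why: Heterogeneous catalytic hydrogenation adds both hydrogens syn from the ring face opposite the cis-disposed CH2OSi and aryl groups, which pushes the new benzyl group onto their face and sets lactone C3 (target C4) as R, giving the all-cis lactone.

Step 5
Reactants: 11 (3R,4R,5R)-all-cis lactone
Product: 12 (1R,2R,3R)-2-{[(tert-butyldimethylsilyl)oxy]methyl}-3-[(2,4,5-trimethoxyphenyl)methyl]-1-(3,4,5-trimethoxyphenyl)butane-1,4-diol
Conditions: LiBH4 (2.5 equiv), THF, 0 → 25 °C; aq. NH4Cl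
Reagents that add atoms: none
Why: Hydride reduction of the lactone to the 1,4-diol breaks only the acyl C–O bond, and the weakly basic borohydride neither epimerises the α-centre before reduction nor moves or cleaves the silyl ether, so all three stereocentres carry over.

Step 6
Reactants: 12 (1R,2R,3R)-diol
Product: 14 tert-butyldimethyl{[(2R,3R,4R)-2-(3,4,5-trimethoxyphenyl)-4-[(2,4,5-trimethoxyphenyl)methyl]oxolan-3-yl]methoxy}silane, via primary tosylate 13 (not isolated)
Conditions: TsCl (1.2 equiv), pyridine, 0 → 45 °C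
Reagents that add atoms: none
Why: Selective sulfonylation of the primary hydroxyl, then intramolecular Williamson-type 5-exo-tet displacement by the neutral benzylic hydroxyl, closes the ring at the primary carbon, so no bond to a stereocentre is broken and the all-cis array is kept.

Step 7
Reactants: 14 (2R,3R,4R)-silyl ether
Product: 15 [(2R,3R,4R)-2-(3,4,5-trimethoxyphenyl)-4-[(2,4,5-trimethoxyphenyl)methyl]oxolan-3-yl]methanol
Conditions: Bu4NF (1.5 equiv), THF, 0 → 25 °C
Reagents that add atoms: none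
Why: Fluoride-induced desilylation cleaves only the Si–O bond and leaves the base-stable tetrahydrofuran and its three stereocentres untouched.

**Compound list**

1 | tert-butyldimethyl(prop-2-en-1-yloxy)silane | C=CCO[Si](C)(C)C(C)(C)C | starting material
2 | (E)-but-2-enal (crotonaldehyde) | C/C=C/C=O | starting material
3 | (E)-4-[(tert-butyldimethylsilyl)oxy]but-2-enal | O=C/C=C/CO[Si](C)(C)C(C)(C)C | intermediate
4 | 3,4,5-trimethoxybenzaldehyde | COc1cc(C=O)cc(OC)c1OC | starting material
5 | carbene-bound homoenolate: dienaminol from 3 and the cis-2-mesityl-indeno-triazolo-oxazinylidene (one enantiomer, drawn without stereodescriptors), nucleophilic at the carbon bearing CH2OSi; enaminol C=C geometry not defined | OC(/C=C/CO[Si](C)(C)C(C)(C)C)=C1N(c2c(C)cc(C)cc2C)N=C2COC3Cc4ccccc4C3N12 | intermediate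
6 | (4R,5R)-4-{[(tert-butyldimethylsilyl)oxy]methyl}-5-(3,4,5-trimethoxyphenyl)oxolan-2-one (4,5-cis) | O=C1C[C@H](CO[Si](C)(C)C(C)(C)C)[C@H](c2cc(OC)c(OC)c(OC)c2)O1 | intermediate
7 | 2,4,5-trimethoxybenzaldehyde | COc1cc(OC)c(C=O)cc1OC | starting material
8 | (4R,5R)-4-{[(tert-butyldimethylsilyl)oxy]methyl}-3-[hydroxy(2,4,5-trimethoxyphenyl)methyl]-5-(3,4,5-trimethoxyphenyl)oxolan-2-one, formed as its lithium alkoxide; mixture at C3 and the carbinol carbon | O=C1C(C(O)c2cc(OC)c(OC)cc2OC)[C@H](CO[Si](C)(C)C(C)(C)C)[C@H](c2cc(OC)c(OC)c(OC)c2)O1 | intermediate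
9 | methanesulfonate of 8; same mixture | O=C1C(C(OS(C)(=O)=O)c2cc(OC)c(OC)cc2OC)[C@H](CO[Si](C)(C)C(C)(C)C)[C@H](c2cc(OC)c(OC)c(OC)c2)O1 | intermediate
10 | (3E,4R,5R)-4-{[(tert-butyldimethylsilyl)oxy]methyl}-3-[(2,4,5-trimethoxyphenyl)methylidene]-5-(3,4,5-trimethoxyphenyl)oxolan-2-one | O=C1/C(=C/c2cc(OC)c(OC)cc2OC)[C@H](CO[Si](C)(C)C(C)(C)C)[C@H](c2cc(OC)c(OC)c(OC)c2)O1 | intermediate
11 | (3R,4R,5R)-4-{[(tert-butyldimethylsilyl)oxy]methyl}-3-[(2,4,5-trimethoxyphenyl)methyl]-5-(3,4,5-trimethoxyphenyl)oxolan-2-one (all-cis) | O=C1[C@H](Cc2cc(OC)c(OC)cc2OC)[C@H](CO[Si](C)(C)C(C)(C)C)[C@H](c2cc(OC)c(OC)c(OC)c2)O1 | intermediate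
12 | (1R,2R,3R)-2-{[(tert-butyldimethylsilyl)oxy]methyl}-3-[(2,4,5-trimethoxyphenyl)methyl]-1-(3,4,5-trimethoxyphenyl)butane-1,4-diol | OC[C@H](Cc1cc(OC)c(OC)cc1OC)[C@H](CO[Si](C)(C)C(C)(C)C)[C@H](c1cc(OC)c(OC)c(OC)c1)O | intermediate
13 | (2R,3R,4R)-3-{[(tert-butyldimethylsilyl)oxy]methyl}-4-hydroxy-2-[(2,4,5-trimethoxyphenyl)methyl]-4-(3,4,5-trimethoxyphenyl)butyl 4-methylbenzenesulfonate | Cc1ccc(cc1)S(=O)(=O)OC[C@H](Cc1cc(OC)c(OC)cc1OC)[C@H](CO[Si](C)(C)C(C)(C)C)[C@H](c1cc(OC)c(OC)c(OC)c1)O | intermediate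
14 | tert-butyldimethyl{[(2R,3R,4R)-2-(3,4,5-trimethoxyphenyl)-4-[(2,4,5-trimethoxyphenyl)methyl]oxolan-3-yl]methoxy}silane (all-cis) | COc1cc(OC)c(OC)cc1C[C@H]1CO[C@@H](c2cc(OC)c(OC)c(OC)c2)[C@H]1CO[Si](C)(C)C(C)(C)C | intermediate
15 | [(2R,3R,4R)-2-(3,4,5-trimethoxyphenyl)-4-[(2,4,5-trimethoxyphenyl)methyl]oxolan-3-yl]methanol (all-cis) | COc1cc(OC)c(OC)cc1C[C@H]1CO[C@@H](c2cc(OC)c(OC)c(OC)c2)[C@H]1CO | target

**Step count and risk**

Total steps: 7. Longest linear sequence: 7 (1 → 3 → 6 → 10 → 11 → 12 → 14 → 15); aldehydes 2, 4 and 7 are bought.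

Steps most likely to fail:

Step 2. The risks are loss of silyloxide from homoenolate 5 (the CH2OSi group sits next to the nucleophilic carbon), enal self-annulation, a modest cis:trans ratio and an unproven level of enantioselectivity. The fallback sets out from 4 and comes back at 6 by an auxiliary-controlled anti-aldol route with normal polarity. (R)-4-Benzyloxazolidin-2-one is acylated with pent-4-enoyl chloride (n-BuLi, THF, −78 °C) to give (4R)-4-benzyl-3-(pent-4-enoyl)-1,3-oxazolidin-2-one F1. MgCl2 (10 mol %), Et3N and Me3SiCl in EtOAc at 25 °C add F1 to 4; the chelated Z-enolate is attacked on the face away from the benzyl group and gives the O-silylated anti adduct (4R)-4-benzyl-3-[(2S,3R)-2-(prop-2-en-1-yl)-3-(3,4,5-trimethoxyphenyl)-3-(trimethylsilyloxy)propanoyl]-1,3-oxazolidin-2-one F2. TFA in MeOH frees (4R)-4-benzyl-3-[(2S,3R)-3-hydroxy-2-(prop-2-en-1-yl)-3-(3,4,5-trimethoxyphenyl)propanoyl]-1,3-oxazolidin-2-one F3. LiBH4 (THF, 1 equiv MeOH, 0 °C) removes the auxiliary and gives (1R,2R)-2-(prop-2-en-1-yl)-1-(3,4,5-trimethoxyphenyl)propane-1,3-diol F4. t-BuMe2SiCl and imidazole (CH2Cl2, 0 °C) silylate only the primary hydroxyl to give (1R,2R)-2-{[(tert-butyldimethylsilyl)oxy]methyl}-1-(3,4,5-trimethoxyphenyl)pent-4-en-1-ol F5. OsO4 (cat.), NaIO4 and 2,6-lutidine in dioxane–water cleave the terminal alkene, and the aldehyde closes to (4R,5R)-4-{[(tert-butyldimethylsilyl)oxy]methyl}-5-(3,4,5-trimethoxyphenyl)oxolan-2-ol F6. TEMPO (cat.) with PhI(OAc)2 in CH2Cl2 oxidises F6 to 6.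

Step 4. The risks are hydrogenolysis of the benzylic C5–O bond of the lactone on palladium and incomplete face selectivity. The fallback sets out from 10 and comes back at 11 by conjugate hydride addition and kinetic protonation instead of hydrogenation. LiBH(s-Bu)3 (THF, −78 °C) adds hydride to the benzylic terminus of 10 and gives lithium (4R,5R)-4-{[(tert-butyldimethylsilyl)oxy]methyl}-3-[(2,4,5-trimethoxyphenyl)methyl]-5-(3,4,5-trimethoxyphenyl)-4,5-dihydrofuran-2-olate F7. F7 is protonated at −78 °C by 2,6-di-tert-butylphenol from the face opposite the CH2OSi and aryl groups, giving 11 with no metal surface present.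

Step 6. The risks are sulfonylation of the benzylic hydroxyl (ionisation, loss of C2 configuration) and silyl migration in 12 that would let the wrong oxygen close the ring. The fallback sets out from 11 and comes back at 14, keeping the ring oxygen in place and removing the carbonyl instead. i-Bu2AlH (CH2Cl2, −78 °C) reduces 11 to (3R,4R,5R)-4-{[(tert-butyldimethylsilyl)oxy]methyl}-3-[(2,4,5-trimethoxyphenyl)methyl]-5-(3,4,5-trimethoxyphenyl)oxolan-2-ol F8 (anomer mixture). Et3SiH with BF3·OEt2 (CH2Cl2, −78 °C) reduces the cyclic oxocarbenium ion formed at the former carbonyl carbon and gives 14. The temperature is kept low because the benzylic C2–O bond can ionise under Lewis acid.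

**Further compounds**

F1 | step 2 | (4R)-4-benzyl-3-(pent-4-enoyl)-1,3-oxazolidin-2-one | C=CCCC(=O)N1[C@H](Cc2ccccc2)COC1=O
F2 | step 2 | (4R)-4-benzyl-3-[(2S,3R)-2-(prop-2-en-1-yl)-3-(3,4,5-trimethoxyphenyl)-3-(trimethylsilyloxy)propanoyl]-1,3-oxazolidin-2-one | C=CC[C@H](C(=O)N1[C@H](Cc2ccccc2)COC1=O)[C@H](c1cc(OC)c(OC)c(OC)c1)O[Si](C)(C)C
F3 | step 2 | (4R)-4-benzyl-3-[(2S,3R)-3-hydroxy-2-(prop-2-en-1-yl)-3-(3,4,5-trimethoxyphenyl)propanoyl]-1,3-oxazolidin-2-one | C=CC[C@H](C(=O)N1[C@H](Cc2ccccc2)COC1=O)[C@H](c1cc(OC)c(OC)c(OC)c1)O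
F4 | step 2 | (1R,2R)-2-(prop-2-en-1-yl)-1-(3,4,5-trimethoxyphenyl)propane-1,3-diol | C=CC[C@H](CO)[C@H](c1cc(OC)c(OC)c(OC)c1)O
F5 | step 2 | (1R,2R)-2-{[(tert-butyldimethylsilyl)oxy]methyl}-1-(3,4,5-trimethoxyphenyl)pent-4-en-1-ol | C=CC[C@H](CO[Si](C)(C)C(C)(C)C)[C@H](c1cc(OC)c(OC)c(OC)c1)O
F6 | step 2 | (4R,5R)-4-{[(tert-butyldimethylsilyl)oxy]methyl}-5-(3,4,5-trimethoxyphenyl)oxolan-2-ol (anomer mixture) | OC1C[C@H](CO[Si](C)(C)C(C)(C)C)[C@H](c2cc(OC)c(OC)c(OC)c2)O1
F7 | step 4 | lithium (4R,5R)-4-{[(tert-butyldimethylsilyl)oxy]methyl}-3-[(2,4,5-trimethoxyphenyl)methyl]-5-(3,4,5-trimethoxyphenyl)-4,5-dihydrofuran-2-olate | [Li]OC1=C(Cc2cc(OC)c(OC)cc2OC)[C@H](CO[Si](C)(C)C(C)(C)C)[C@H](c2cc(OC)c(OC)c(OC)c2)O1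
F8 | step 6 | (3R,4R,5R)-4-{[(tert-butyldimethylsilyl)oxy]methyl}-3-[(2,4,5-trimethoxyphenyl)methyl]-5-(3,4,5-trimethoxyphenyl)oxolan-2-ol (anomer mixture) | OC1[C@H](Cc2cc(OC)c(OC)cc2OC)[C@H](CO[Si](C)(C)C(C)(C)C)[C@H](c2cc(OC)c(OC)c(OC)c2)O1
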